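A leftover opens the blue run: at 15.0 h, E and D together hold 14.0 % of the charge, and 86.0 % stands in neither.

| setting | blue | amber | flask |
|---|---|---|---|
| X | 0.050 M | 0.025 M | 0.050 M |
| remark | the very flask that is asked about, followed so far | run made earlier |  |
| time |  |  | 30 h |

| run | time / h | E / % | D / % |
|---|---|---|---|
| blue | 3.00 | 10.6 | 3.8 |
| blue | 6.00 | 8.7 | 5.6 |
| blue | 10.0 | 8.0 | 6.9 |
| blue | 12.0 | 7.0 | 7.2 |
| blue | 15.0 | 6.4 | 7.6 |
| amber | 2.50 | 11.7 | 2.4 |
| amber | 5.00 | 11.1 | 5.9 |
| amber | 8.00 | 9.3 | 7.6 |
| amber | 10.0 | 9.1 | 7.9 |
| amber | 12.0 | 9.0 | 8.6 |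

(standard deviation of a reading: 0.5 percentage points)



* ratio of E to D at 10 min
* ratio of E to D at 2.0 h
* ratio of E to D at 30 h

In blue, D gains 3.8 % of the charge by 3.00 h while E rises from nothing. Yet it gains 1.8 percentage points in the stretch to 6.00 h, with E already high. Replace each curve by its mean, taking a straight rise as half its end value. Per hour and per unit of mean E, the first stretch then gives 0.239 h⁻¹ in blue and 0.164 h⁻¹ in amber, but the later blue stretch gives 0.0622 h⁻¹. The later figure is taken here as a net one, D made less D lost. The early figures, with little D present, are taken as the making.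

Their mean, 0.202 h⁻¹, is kept as a reading with the scatter of these few points: D gained per hour per unit of mean E while D is small, the passage constant, an apparent first-order rate constant. E falls after the first reading, so its curve bends, its mean over the first stretch is taken to lie above the straight one, and the constant then reads high. On a straight rise, E/D is two over the constant times the time. The reckoning here therefore puts the ratio at 10 min near 59.5, an estimate that leans low.

The forecast gives 40 at 10 min, 4.3 at 2.0 h and 0.8 at 30 h. Its figure at 10 min lies below the one reckoned here, on the ground that “Any small direct route to D would lower this sharply”.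

The flask gives 71.3, 4.87 and 0.552 at the same times.

    X ⇌ E (K = 0.600, k = 0.00276 min⁻¹)
    E ⇌ D (K = 3.58, k = 0.00273 min⁻¹)
    D ⇌ L (K = 2.52, k = 0.00247 min⁻¹)
    X ⇌ Q (K = 1.60, k = 0.00777 min⁻¹)
    2 X → Z (k = 0.0563 M⁻¹ min⁻¹)

The half-life of E by its forward turning into D is 4.2 h, short against the 30 h of the flask, and the passage constant reckons it as 3.43 h. In this flask E and D stand equal at 11.4 h, and E ends below D. The passage constant carries no charge in its reckoning, so it gives 59.5 again for the neighbour flask with 0.20 M of X, which stands at 69.7 at 10 min.

(All runs are simulated from invented constants, and the scatter is random.)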